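**Strategy.** The carbocycle of the 1,2-dihydronaphthalene is disconnected at C1–C2 and C3=C4 into a 2-(pyranonylmethyl)benzaldehyde and methyl (E)-4-oxobut-2-enoate. The route exploits that C1 is a diarylmethane carbon between C8a of the catechol ring and C3′ of the pyranone, and that C4 sits at aldehyde level on C4a. Light turns this aldehyde into a hydroxy-o-quinodimethane; a chiral iminium ion of the enal traps it, the enamine closes onto the re-formed aldehyde and water is lost. One operation thus closes the carbocycle on the finished arene and pyranone, sets C1 and C2 (trans, 1R,2R) and leaves C3 as a formyl group for Pinnick oxidation.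

Key step: step 7

Remark: locants follow the target (C1 bears the pyranone, C2 the methyl ester, C3 the carboxyl or formyl group, C4 is the vinylic CH; pyranone atoms are primed). The (R)-amine in step 7 is assigned from the usual shielding model of diarylprolinol silyl ether iminium ions, and the (S)-amine would be used if the opposite sense were found. 2-Bromo-4,5-dihydroxybenzaldehyde and methyl (E)-4-oxobut-2-enoate are taken as commercial.

Step 1
Reactants: 1 ethyl tiglate; 2 diethyl oxalate
Product: 4 3-methyl-2-oxo-2H-pyran-6-carboxylic acid, via potassium dienolate 3 (not isolated)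
Conditions: KOEt, EtOH–Et2O, 0 °C to rt; then conc. HCl, 100 °C
Reagents that add atoms: water, O
Why: Vinylogous (γ) Claisen condensation of the tiglate dienolate with the non-enolisable oxalate should give the stabilised potassium salt 3, and hot HCl should isomerise the C4=C5 bond, lactonise the enol onto the tiglate ester and hydrolyse the remaining ester (the classical oxalate–crotonate route to 2-pyranone-6-carboxylic acids).

Step 2
Reactants: 4 3-methyl-2-oxo-2H-pyran-6-carboxylic acid
Product: 5 tert-butyl 3-methyl-2-oxo-2H-pyran-6-carboxylate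
Conditions: Cl3CC(=NH)Ot-Bu, BF3·OEt2 (cat.), CH2Cl2–cyclohexane, rt
Reagents that add atoms: tert-butyl 2,2,2-trichloroacetimidate, CC(C)(C)OC(=N)C(Cl)(Cl)Cl
Why: Acid-catalysed tert-butylation of the carboxylic acid by the imidate needs no base, which the electrophilic pyranone would not tolerate.

Step 3
Reactants: 5 tert-butyl 3-methyl-2-oxo-2H-pyran-6-carboxylate
Product: 6 tert-butyl 3-(bromomethyl)-2-oxo-2H-pyran-6-carboxylate
Conditions: NBS (1.05 equiv), AIBN (cat.), PhCF3, 85 °C
Reagents that add atoms: N-bromosuccinimide, O=C1CCC(=O)N1Br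
Why: Wohl–Ziegler bromination should take the methyl group on C3′, the only allylic C–H of the ring diene, as it does in 3-methylcoumarins.

Step 4
Reactants: 7 2-bromo-4,5-dihydroxybenzaldehyde
Product: 8 2-bromo-4,5-bis(methoxymethoxy)benzaldehyde
Conditions: MOMCl, i-Pr2NEt, CH2Cl2, 0 °C to rt
Reagents that add atoms: chloromethyl methyl ether, COCCl
Why: O-Alkylation of both phenols gives a base-stable, acid-labile catechol protection that is removed together with the tert-butyl ester at the end.

Step 5
Reactants: 8 2-bromo-4,5-bis(methoxymethoxy)benzaldehyde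
Product: 9 4,5-bis(methoxymethoxy)-2-(4,4,5,5-tetramethyl-1,3,2-dioxaborolan-2-yl)benzaldehyde
Conditions: B2pin2, Pd(dppf)Cl2 (3 mol %), KOAc, 1,4-dioxane, 85 °C
Reagents that add atoms: bis(pinacolato)diboron, CC1(C)OB(OC1(C)C)B1OC(C)(C)C(C)(C)O1
Why: Miyaura borylation of the aryl bromide tolerates the aldehyde and the MOM ethers under the weakly basic acetate conditions.

Step 6
Reactants: 6 tert-butyl 3-(bromomethyl)-2-oxo-2H-pyran-6-carboxylate; 9 4,5-bis(methoxymethoxy)-2-(4,4,5,5-tetramethyl-1,3,2-dioxaborolan-2-yl)benzaldehyde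
Product: 10 tert-butyl 3-[2-formyl-4,5-bis(methoxymethoxy)benzyl]-2-oxo-2H-pyran-6-carboxylate
Conditions: Pd(PPh3)4 (5 mol %), K3PO4, toluene–H2O (10:1), 60 °C
Reagents that add atoms: none
Why: Suzuki–Miyaura sp2–sp3 coupling of an arylboronate with an activated allylic/benzylic-type bromide should proceed at mild temperature because oxidative addition to this C–Br bond is fast, as in the coupling of 3-(halomethyl)coumarins.

Step 7
Reactants: 10 tert-butyl 3-[2-formyl-4,5-bis(methoxymethoxy)benzyl]-2-oxo-2H-pyran-6-carboxylate; 11 methyl (E)-4-oxobut-2-enoate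
Product: 14 methyl (1R,2R)-1-[6-(tert-butoxycarbonyl)-2-oxo-2H-pyran-3-yl]-3-formyl-6,7-bis(methoxymethoxy)-1,2-dihydronaphthalene-2-carboxylate, via photoenol 12 (not isolated), via tetralol aldehyde 13 (not isolated)
Conditions: 11 (2 equiv), (R)-diphenylprolinol trimethylsilyl ether (20 mol %), PhCO2H (20 mol %), degassed toluene, 365 nm LED, 10 °C; then dark, 40 °C
Reagents that add atoms: none
Why: Proposed new method: excitation of the aryl aldehyde of 10 and 1,5-hydrogen transfer from the doubly activated ArCH2(pyranonyl) group should give the (E,E)-hydroxy-o-quinodimethane 12, whose CH(pyranonyl) terminus adds with rearomatisation to the β-carbon (the one bearing CO2Me) of the iminium ion of 11, after which the enamine attacks the regenerated aryl aldehyde to give tetralol 13 and loss of water and hydrolysis release enal 14 and the amine. The closest known reactions are the light-driven iminium-catalysed β-benzylation of enals with photoenols of 2-alkylbenzophenones, the photoenolisation/Diels–Alder reaction of 2-benzylbenzaldehydes with fumarate-type dienophiles and the amine-catalysed Michael/aldol condensation of ortho-formyl benzylic pronucleophiles with enals; their combination on an aldehyde-derived photoenol is new. The carbocycle closes as a stepwise formal [4+2] annulation, C1–C2 first and then C3–C4 by a 6-(enolexo)-exo-trig enamine aldol. C2 is set by the catalyst, whose CPh2(OTMS) group shields one face of the E,s-trans iminium ion so that the dienol adds to the Re face of the β-carbon (2R); C1 is set relative to C2 by the outward position of the pyranonyl group on 12 and the endo placement of the iminium unit, which puts the pyranone and CO2Me trans (1R). The step needs regioselectivity (C1 to the ester-bearing carbon, secured by iminium activation of the formyl group), preference of 12 for the iminium ion over the free enal (secured by the far higher electrophilicity of the iminium ion) and excitation of the benzaldehyde and not the pyranone (secured at 365 nm, where the 2-pyranone chromophore absorbs little).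

Step 8
Reactants: 14 methyl (1R,2R)-1-[6-(tert-butoxycarbonyl)-2-oxo-2H-pyran-3-yl]-3-formyl-6,7-bis(methoxymethoxy)-1,2-dihydronaphthalene-2-carboxylate
Product: 15 (1R,2R)-1-[6-(tert-butoxycarbonyl)-2-oxo-2H-pyran-3-yl]-2-(methoxycarbonyl)-6,7-bis(methoxymethoxy)-1,2-dihydronaphthalene-3-carboxylic acid
Conditions: NaClO2, NaH2PO4, 2-methyl-2-butene, t-BuOH–H2O, 0 °C to rt
Reagents that add atoms: sodium chlorite, [Na+].[O-]Cl=O
Why: Pinnick oxidation should convert the conjugated aldehyde into the acid at about pH 4 without touching the alkene, the MOM ethers, the esters or the two stereocentres, the alkene scavenger removing hypochlorous acid before it can chlorinate the electron-rich ring.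

Step 9
Reactants: 15 (1R,2R)-1-[6-(tert-butoxycarbonyl)-2-oxo-2H-pyran-3-yl]-2-(methoxycarbonyl)-6,7-bis(methoxymethoxy)-1,2-dihydronaphthalene-3-carboxylic acid
Product: 16 (1R,2R)-1-(6-carboxy-2-oxo-2H-pyran-3-yl)-6,7-dihydroxy-2-(methoxycarbonyl)-1,2-dihydronaphthalene-3-carboxylic acid (CNP0239263.1)
Conditions: TFA–CH2Cl2–H2O (10:10:1), 0 °C to rt
Reagents that add atoms: none
Why: Acidolysis should cleave both MOM acetals and the tert-butyl ester in one operation, while the methyl ester, the lactone, the conjugated acid and the non-epimerising acidic medium leave C1 and C2 as set.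

**Compound list**

1 | ethyl tiglate, ethyl (E)-2-methylbut-2-enoate | C/C=C(\C)C(=O)OCC | starting material
2 | diethyl oxalate | CCOC(=O)C(=O)OCC | starting material
3 | potassium (2Z,4E)-1,6-diethoxy-5-methyl-1,6-dioxohexa-2,4-dien-2-olate (potassium dienolate) | CCOC(=O)/C([O-])=C/C=C(\C)C(=O)OCC.[K+] | intermediate
4 | 3-methyl-2-oxo-2H-pyran-6-carboxylic acid | Cc1ccc(C(=O)O)oc1=O | intermediate
5 | tert-butyl 3-methyl-2-oxo-2H-pyran-6-carboxylate | Cc1ccc(C(=O)OC(C)(C)C)oc1=O | intermediate
6 | tert-butyl 3-(bromomethyl)-2-oxo-2H-pyran-6-carboxylate | BrCc1ccc(C(=O)OC(C)(C)C)oc1=O | intermediate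
7 | 2-bromo-4,5-dihydroxybenzaldehyde | O=Cc1cc(O)c(O)cc1Br | starting material
8 | 2-bromo-4,5-bis(methoxymethoxy)benzaldehyde | O=Cc1cc(OCOC)c(OCOC)cc1Br | intermediate
9 | 4,5-bis(methoxymethoxy)-2-(4,4,5,5-tetramethyl-1,3,2-dioxaborolan-2-yl)benzaldehyde | O=Cc1cc(OCOC)c(OCOC)cc1B1OC(C)(C)C(C)(C)O1 | intermediate
10 | tert-butyl 3-[2-formyl-4,5-bis(methoxymethoxy)benzyl]-2-oxo-2H-pyran-6-carboxylate | O=Cc1cc(OCOC)c(OCOC)cc1Cc1ccc(C(=O)OC(C)(C)C)oc1=O | intermediate
11 | methyl (E)-4-oxobut-2-enoate | COC(=O)/C=C/C=O | starting material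
12 | photoenol: tert-butyl 3-{(E)-[(6E)-6-(hydroxymethylidene)-3,4-bis(methoxymethoxy)cyclohexa-2,4-dien-1-ylidene]methyl}-2-oxo-2H-pyran-6-carboxylate | O/C=C1\C=C(OCOC)C(OCOC)=C/C1=C\c1ccc(C(=O)OC(C)(C)C)oc1=O | intermediate
13 | tetralol aldehyde: methyl (1R,2R)-1-[6-(tert-butoxycarbonyl)-2-oxo-2H-pyran-3-yl]-3-formyl-4-hydroxy-6,7-bis(methoxymethoxy)-1,2,3,4-tetrahydronaphthalene-2-carboxylate (C3 and C4 as formed, both lost on dehydration) | COC(=O)[C@H]1C(C=O)C(O)c2cc(OCOC)c(OCOC)cc2[C@@H]1c1ccc(C(=O)OC(C)(C)C)oc1=O | intermediate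
14 | methyl (1R,2R)-1-[6-(tert-butoxycarbonyl)-2-oxo-2H-pyran-3-yl]-3-formyl-6,7-bis(methoxymethoxy)-1,2-dihydronaphthalene-2-carboxylate | COC(=O)[C@H]1C(C=O)=Cc2cc(OCOC)c(OCOC)cc2[C@@H]1c1ccc(C(=O)OC(C)(C)C)oc1=O | intermediate
15 | (1R,2R)-1-[6-(tert-butoxycarbonyl)-2-oxo-2H-pyran-3-yl]-2-(methoxycarbonyl)-6,7-bis(methoxymethoxy)-1,2-dihydronaphthalene-3-carboxylic acid | COC(=O)[C@H]1C(C(=O)O)=Cc2cc(OCOC)c(OCOC)cc2[C@@H]1c1ccc(C(=O)OC(C)(C)C)oc1=O | intermediate
16 | (1R,2R)-1-(6-carboxy-2-oxo-2H-pyran-3-yl)-6,7-dihydroxy-2-(methoxycarbonyl)-1,2-dihydronaphthalene-3-carboxylic acid | COC(=O)[C@H]1C(C(=O)O)=Cc2cc(O)c(O)cc2[C@@H]1c1ccc(C(=O)O)oc1=O | target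

**Totals.** Total step count: 9. Longest linear sequence: 7 (steps 1, 2, 3, 6, 7, 8, 9).

**Steps most likely to fail**

Step 7 (proposed new method). Three processes may spoil it:
- racemic background addition of the photoenol to the free enal, or acid-promoted reketonisation of the photoenol before it is trapped;
- weak control of C1 relative to C2;
- secondary photoreactions of the pyranone or of the conjugated product.

The fallback sets out from 10 and 11 and comes back at 14. Irradiation of 10 with 11 at 365 nm in degassed toluene without amine is the uncatalysed photoenolisation/Diels–Alder reaction known for 2-benzylbenzaldehydes and electron-poor alkenes. The more activating formyl group should direct C1 to the ester-bearing carbon, and endo addition through 12 should give the 1,2-trans tetralol as a racemate, that is 13 together with the mirror-image tetralol aldehyde F1. PPTS in toluene at 40 °C should dehydrate both to the racemic enal, 14 together with the mirror-image enal F2. Preparative chromatography on a chiral stationary phase then separates 14 from F2.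

Step 6. Protodeboronation of the ortho-formyl arylboronate, hydroxide-induced opening of the pyranone lactone and hydrolysis of the allylic bromide may all compete under the aqueous basic conditions. The fallback sets out from 8 and 6 and comes back at 10. Palladium-catalysed stannylation of 8 with hexabutylditin (Pd(PPh3)4, toluene, 110 °C) should give 4,5-bis(methoxymethoxy)-2-(tributylstannyl)benzaldehyde F3. A base-free Stille coupling of F3 with 6 (Pd2(dba)3, AsPh3, DMF, 60 °C) should then give 10.

Step 3. Over-bromination at the methyl group, competing bromination of the ring and HBr-induced loss of the tert-butyl ester may lower the selectivity of the radical step. The fallback sets out from 2 and comes back at 6, with the bromine placed ionically: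
- Condensation of 2 with ethyl crotonate under the conditions of step 1 should give 2-oxo-2H-pyran-6-carboxylic acid F4.
- The trichloroacetimidate of step 2 should convert it into tert-butyl 2-oxo-2H-pyran-6-carboxylate F5.
- Bromine addition followed by elimination with Et3N should give tert-butyl 3-bromo-2-oxo-2H-pyran-6-carboxylate F6.
- Stille coupling with (tributylstannyl)methanol (Pd(PPh3)4, dioxane, 90 °C) should give tert-butyl 3-(hydroxymethyl)-2-oxo-2H-pyran-6-carboxylate F7.
- An Appel reaction (CBr4, PPh3, CH2Cl2, 0 °C) should give 6.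

**Further compounds**

F1 | step 7 | mirror-image tetralol aldehyde: methyl (1S,2S)-1-[6-(tert-butoxycarbonyl)-2-oxo-2H-pyran-3-yl]-3-formyl-4-hydroxy-6,7-bis(methoxymethoxy)-1,2,3,4-tetrahydronaphthalene-2-carboxylate | COC(=O)[C@@H]1C(C=O)C(O)c2cc(OCOC)c(OCOC)cc2[C@H]1c1ccc(C(=O)OC(C)(C)C)oc1=O
F2 | step 7 | mirror-image enal: methyl (1S,2S)-1-[6-(tert-butoxycarbonyl)-2-oxo-2H-pyran-3-yl]-3-formyl-6,7-bis(methoxymethoxy)-1,2-dihydronaphthalene-2-carboxylate | COC(=O)[C@@H]1C(C=O)=Cc2cc(OCOC)c(OCOC)cc2[C@H]1c1ccc(C(=O)OC(C)(C)C)oc1=O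
F3 | step 6 | 4,5-bis(methoxymethoxy)-2-(tributylstannyl)benzaldehyde | CCCC[Sn](CCCC)(CCCC)c1cc(OCOC)c(OCOC)cc1C=O
F4 | step 3 | 2-oxo-2H-pyran-6-carboxylic acid | O=C(O)c1cccc(=O)o1
F5 | step 3 | tert-butyl 2-oxo-2H-pyran-6-carboxylate | CC(C)(C)OC(=O)c1cccc(=O)o1
F6 | step 3 | tert-butyl 3-bromo-2-oxo-2H-pyran-6-carboxylate | CC(C)(C)OC(=O)c1ccc(Br)c(=O)o1
F7 | step 3 | tert-butyl 3-(hydroxymethyl)-2-oxo-2H-pyran-6-carboxylate | CC(C)(C)OC(=O)c1ccc(CO)c(=O)o1
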